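If you take over the bench at 40 h, expect this flask, the epsilon run carried on, to hold what it has held since 1.50 h: target scattered about 17.7%, and starting material reading 0.2% at 20.0 h, less than the scatter of 1 percentage point.

in all of them: starting material 20 mM

|  | second substrate | solid reagent | remark | time |
|---|---|---|---|---|
| epsilon | 0.20 equiv | 3 equiv | the very flask that is asked about, followed so far |  |
| zeta | 0.10 equiv | 3 equiv | run made earlier |  |
| flask | 0.200 equiv | 3.00 equiv |  | 40 h |

- epsilon (time / h: target / %, starting material / %): 1.50: 17.5, 0; 5.00: 17.2, 1.9; 8.00: 18.5, 0.7; 12.0: 16.9, 0; 20.0: 16.9, 0.2; 25.0: 19.4, 1.4
- zeta (time / min: target / %, starting material / %): 6.00: 7.9, 76.2; 15.0: 14.0, 47.9; 30.0: 16.4, 17.5; 50.0: 18.1, 4.2; 60.0: 17.5, 4.7; 80.0: 18.5, 0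

(standard deviation of a reading: 1 percentage point)

- Tuesday's: at 40 h add starting material, 50.0% of the amount charged, then wait 3.0 d
- Monday's: at 40 h take out 90% of the target then present, then wait 3.0 d
- Thursday's: change nothing and wait 3.0 d more

- target, in percent of the starting material first charged, at 40 h
- the option that brings most further target ("none" if no option brings more than 2 percentage points) (Tuesday's / Monday's / Thursday's / none)
- target present, with what was taken out counted in, in percent of the starting material first charged, after Tuesday's
- target present, with what was taken out counted in, in percent of the starting material first charged, after Monday's

- solid, in amounts per volume of the solution: solid reagent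
- removed target is counted in
- at the start none of the solid reagent is in solution
- additions bring no volume worth counting

The zeta run, charged with half the second substrate of this flask, shows the target growing to a last reading of 18.5%, beside the epsilon plateau. We take the instantaneous selectivity, target gained per starting material consumed: it reads 0.332 while target averages 3.95%, and 0.0938 while target averages 16.1%. Drawn straight, this fall reaches zero at the ceiling, the target level at which further starting material adds no net target, 20.8%.

This flask stands 3.1 points below that ceiling. With selectivity shrinking in step with the gap, Tuesday's addition of half a charge should gain 1.9 points, narrowly less than 2 points, giving 19.6%. Monday's and Thursday's bring no starting material, so we expect the count, removed target included, to stay at the plateau. Our call is to leave the flask alone.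

The forecast gives 17.7% but names Monday's, with 26.6% after Tuesday's and 30.8% after Monday's, reading the target as “relaxing into a fast equilibrium with a by-product”.

The flask gives 17.9%, option none, 19.1% after Tuesday's and 17.9% after Monday's.

    starting material + partner → target (k = 0.150 /M/s)
    solid reagent ⇌ partner, rate k2*(cs2 - [partner]) while solid is left; crystals form when [partner] > cs2 (solubility = 4.10 mM, k = 0.0120 /s)
    starting material + second substrate → cross product (k = 0.210 /M/s)
    second substrate + partner → second product (k = 0.580 /M/s)
    starting material + target → side product (k = 0.150 /M/s)

At 40.0 h side product holds 67.8% of the starting material charged to this flask, two to each side product. Tuesday's gain of 1.2 points lies within the 2.9 points between 17.9% and the ceiling. Carried as the same amount to the neighbour charged with a quarter of the starting material, where partner stands at 4.10 mM as in this flask, the ceiling becomes 83.3% of that charge, and that flask stands below it at 46.7%.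

Readings and results are simulated for an exercise, noise included.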